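**Retrosynthetic overview**

1. The side chain is numbered C1′ (ring-bound CH2) to C32′. No ring is formed: the naphthalene is bought, carried as its 1,4-dimethoxy ether, and the quinone ring is unmasked last with CAN.
2. Key cut: the C15′–C16′ bond, between the methyl-bearing alkene carbon of the fourth prenyl unit and its CH2 neighbour. A C21 homoallyl pinacol boronate (10) and a C15′-lithioalkene from the (Z)-vinyl iodide (20) are first tethered through boron, then joined by an iodine-triggered 1,2-shift and B/I elimination (Zweifel olefination) that excises boron and turns the Z iodide into the 14′E alkene.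
3. Enabling feature: C15′ is an sp2 carbon bearing only CH3 and flanked by the C14′–H carbon, so it can be a configurationally defined alkenyllithium. C16′ is an unhindered primary CH2, homoallylic to C18′=C19′, that can sit on boron and migrate. The C1–C4 quinone ring tolerates this as the dimethoxynaphthalene.
4. Left half: (S)-citronellyl Grignard plus an 8-bromogeranyl silyl ether (Cu catalysis), then boryl-methylation of the C20 allylic bromide; C27′ comes from (S)-citronellyl bromide.
5. Right half: aryl Grignard plus farnesyl bromide, terminal allylic oxidation, two-carbon aza-enolate homologation to the aldehyde, then α-iodo-Wittig olefination.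

Key step: step 14

**Route**

Step 1
Reactants: 1 geraniol
Product: 2 geranyl tert-butyldimethylsilyl ether
Conditions: TBSCl, imidazole, DMF, rt
Reagents that add atoms: tert-butyldimethylsilyl chloride, CC(C)(C)[Si](C)(C)Cl
Why: Standard silylation of a primary allylic alcohol; the silyl ether should survive the oxidation, bromination and Grignard steps that follow.

Step 2
Reactants: 2 geranyl tert-butyldimethylsilyl ether
Product: 3 (2E,6E)-8-[(tert-butyldimethylsilyl)oxy]-2,6-dimethylocta-2,6-dien-1-ol
Conditions: SeO2 (cat.), t-BuOOH, salicylic acid (cat.), CH2Cl2, 0 °C → rt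
Reagents that add atoms: tert-butyl hydroperoxide, CC(C)(C)OO (oxygen atom, passed on through the SeO2 catalyst, O=[Se]=O)
Why: Riley-type allylic oxidation (ene reaction, then [2,3]-shift) should hydroxylate the E-methyl group of the terminal gem-dimethyl alkene, giving the (E)-allylic alcohol.

Step 3
Reactants: 3 (2E,6E)-8-[(tert-butyldimethylsilyl)oxy]-2,6-dimethylocta-2,6-dien-1-ol
Product: 4 {[(2E,6E)-8-bromo-3,7-dimethylocta-2,6-dien-1-yl]oxy}(tert-butyl)dimethylsilane
Conditions: CBr4, PPh3, CH2Cl2, 0 °C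
Reagents that add atoms: carbon tetrabromide, BrC(Br)(Br)Br
Why: Appel bromination of a primary allylic alcohol under neutral conditions should proceed by direct displacement, without allylic transposition or loss of the silyl ether.

Step 4
Reactants: 4 {[(2E,6E)-8-bromo-3,7-dimethylocta-2,6-dien-1-yl]oxy}(tert-butyl)dimethylsilane, 5 (S)-citronellyl bromide
Product: 7 tert-butyldimethyl{[(2E,6E,11R)-3,7,11,15-tetramethylhexadeca-2,6,14-trien-1-yl]oxy}silane, via (S)-citronellylmagnesium bromide 6 (not isolated)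
Conditions: 5, Mg, THF, 40 °C; then 4, Li2CuCl4 (5 mol %), THF, −78 → 0 °C
Reagents that add atoms: none
Why: Cu-catalysed coupling of a primary alkyl Grignard reagent with a primary allylic bromide should occur at the bromide-bearing carbon with retention of the E alkene; the stereocentre comes unchanged from 5 (S becomes 11R only through a change of CIP priorities).

Step 5
Reactants: 7 tert-butyldimethyl{[(2E,6E,11R)-3,7,11,15-tetramethylhexadeca-2,6,14-trien-1-yl]oxy}silane
Product: 8 (2E,6E,11R)-3,7,11,15-tetramethylhexadeca-2,6,14-trien-1-ol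
Conditions: TBAF, THF, 0 °C → rt
Reagents that add atoms: none
Why: Fluoride cleavage of the silyl ether is orthogonal to the three alkenes and the stereocentre.

Step 6
Reactants: 8 (2E,6E,11R)-3,7,11,15-tetramethylhexadeca-2,6,14-trien-1-ol
Product: 9 (2E,6E,11R)-1-bromo-3,7,11,15-tetramethylhexadeca-2,6,14-triene
Conditions: CBr4, PPh3, CH2Cl2, −20 → 0 °C; used directly
Reagents that add atoms: carbon tetrabromide, BrC(Br)(Br)Br
Why: Appel bromination of the primary allylic alcohol should give the E allylic bromide without isomerisation, as for farnesyl-type alcohols.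

Step 7
Reactants: 9 (2E,6E,11R)-1-bromo-3,7,11,15-tetramethylhexadeca-2,6,14-triene
Product: 10 4,4,5,5-tetramethyl-2-[(3E,7E,12R)-4,8,12,16-tetramethylheptadeca-3,7,15-trien-1-yl]-1,3,2-dioxaborolane
Conditions: CH2(Bpin)2, NaOt-Bu, THF, rt
Reagents that add atoms: bis[(pinacolato)boryl]methane, CC1(C)OB(CB2OC(C)(C)C(C)(C)O2)OC1(C)C
Why: Deborylative alkylation of a geminal bis(boronate): alkoxide removes one boryl group and the resulting α-boryl carbanion should displace the primary allylic bromide by SN2, adding the CH2–Bpin unit (the future C16′) in one step.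

Step 8
Reactants: 11 1,4-dimethoxy-2-methylnaphthalene
Product: 12 2-bromo-1,4-dimethoxy-3-methylnaphthalene
Conditions: Br2, CH2Cl2, 0 °C
Reagents that add atoms: bromine, BrBr
Why: Electrophilic aromatic bromination should go to C3, the only free position of the doubly activated ring.

Step 9
Reactants: 12 2-bromo-1,4-dimethoxy-3-methylnaphthalene, 13 (2E,6E)-farnesyl bromide
Product: 15 1,4-dimethoxy-2-methyl-3-[(2E,6E)-3,7,11-trimethyldodeca-2,6,10-trien-1-yl]naphthalene, via arylmagnesium bromide 14 (not isolated)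
Conditions: 12, Mg, THF, reflux; then 13, CuBr·SMe2 (10 mol %), THF, −20 → 0 °C
Reagents that add atoms: none
Why: Cu-catalysed allylation of an aryl Grignard reagent with a primary prenyl-type bromide should occur at CH2 with retention of the 2E geometry, since attack at the other allylic terminus would build a quaternary benzylic carbon.

Step 10
Reactants: 15 1,4-dimethoxy-2-methyl-3-[(2E,6E)-3,7,11-trimethyldodeca-2,6,10-trien-1-yl]naphthalene
Product: 16 (2E,6E,10E)-12-(1,4-dimethoxy-3-methylnaphthalen-2-yl)-2,6,10-trimethyldodeca-2,6,10-trien-1-ol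
Conditions: SeO2 (cat.), t-BuOOH, salicylic acid (cat.), CH2Cl2, 0 °C → rt; stopped at partial conversion and 15 recycled
Reagents that add atoms: tert-butyl hydroperoxide, CC(C)(C)OO (oxygen atom, passed on through the SeO2 catalyst, O=[Se]=O)
Why: Riley-type allylic oxidation favours the E-methyl group of the terminal gem-dimethyl alkene over internal allylic CH2 groups, as known for prenylated and geranylated arenes.

Step 11
Reactants: 16 (2E,6E,10E)-12-(1,4-dimethoxy-3-methylnaphthalen-2-yl)-2,6,10-trimethyldodeca-2,6,10-trien-1-ol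
Product: 17 2-[(2E,6E,10E)-12-bromo-3,7,11-trimethyldodeca-2,6,10-trien-1-yl]-1,4-dimethoxy-3-methylnaphthalene
Conditions: CBr4, PPh3, CH2Cl2, 0 °C
Reagents that add atoms: carbon tetrabromide, BrC(Br)(Br)Br
Why: Appel bromination of the primary allylic alcohol is neutral and should leave the aryl ethers and alkenes untouched.

Step 12
Reactants: 17 2-[(2E,6E,10E)-12-bromo-3,7,11-trimethyldodeca-2,6,10-trien-1-yl]-1,4-dimethoxy-3-methylnaphthalene
Product: 19 (4E,8E,12E)-14-(1,4-dimethoxy-3-methylnaphthalen-2-yl)-4,8,12-trimethyltetradeca-4,8,12-trienal, via N-tert-butyl aldimine 18 (not isolated)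
Conditions: MeCH=Nt-Bu, LDA, THF, −78 °C; 17, −78 → 0 °C; then aq. oxalic acid, rt
Reagents that add atoms: N-tert-butylacetaldimine, CC=NC(C)(C)C; water, O
Why: Metalloenamine alkylation: the lithiated acetaldimine should be C-alkylated once at the primary allylic bromide (SN2), and mild acid hydrolysis then releases the aldehyde two carbons longer.

Step 13
Reactants: 19 (4E,8E,12E)-14-(1,4-dimethoxy-3-methylnaphthalen-2-yl)-4,8,12-trimethyltetradeca-4,8,12-trienal
Product: 20 2-[(2E,6E,10E,14Z)-15-iodo-3,7,11-trimethylhexadeca-2,6,10,14-tetraen-1-yl]-1,4-dimethoxy-3-methylnaphthalene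
Conditions: Ph3P(Et)I, n-BuLi, THF, rt; I2, −78 °C; NaHMDS, −20 °C; then 19, −78 → −20 °C
Reagents that add atoms: ethyltriphenylphosphonium iodide, CC[P+](c1ccccc1)(c1ccccc1)c1ccccc1.[I-]; iodine, II
Why: Wittig olefination with the α-iodoethylidene ylide (Stork–Zhao type) is known to give (Z)-2-iodo-2-alkenes under kinetic control, placing iodine cis to the chain.

Step 14
Reactants: 20 2-[(2E,6E,10E,14Z)-15-iodo-3,7,11-trimethylhexadeca-2,6,10,14-tetraen-1-yl]-1,4-dimethoxy-3-methylnaphthalene, 10 4,4,5,5-tetramethyl-2-[(3E,7E,12R)-4,8,12,16-tetramethylheptadeca-3,7,15-trien-1-yl]-1,3,2-dioxaborolane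
Product: 24 1,4-dimethoxy-2-methyl-3-[(2E,6E,10E,14E,18E,22E,27R)-3,7,11,15,19,23,27,31-octamethyldotriaconta-2,6,10,14,18,22,30-heptaen-1-yl]naphthalene, via alkenyllithium 21 (not isolated), via lithium boronate complex 22 (not isolated), via β-iodoalkyl boronic ester 23 (not isolated)
Conditions: 20, t-BuLi (2 equiv), Et2O/THF, −78 °C; 10, −78 °C; I2, THF/MeOH, −78 °C; NaOMe, MeOH, −78 °C → rt; aq. Na2S2O3
Reagents that add atoms: none
Why: Iodine–lithium exchange with retention gives the alkenyllithium, which adds to the boronic ester to form boronate 22, in which boron temporarily tethers the primary C16′ of the left half to the sp2 C15′ of the right half. Iodine then attacks the electron-rich alkenyl–boron π bond and triggers an anti 1,2-shift of the primary alkyl group from boron to C15′ (giving 23), and methoxide induces anti elimination of boron and iodide, so the C15′–C16′ bond is made and the tether is excised in the same flask. The closest known reaction type is the Zweifel olefination of pinacol boronic esters with alkenyllithiums (I2, NaOMe), established for primary alkyl boronic esters and α-methyl-substituted alkenyllithiums. No ring is closed and no stereocentre is created; the two transient stereocentres of 23 are destroyed, and the new stereo-element, the 14′E alkene, is fixed by the stereospecific anti-migration/anti-elimination, which inverts the Z geometry of 20 so that the migrated chain ends up trans to C13′. The step needs exchange at C–I rather than deprotonation of the ArCH2 group (secured by the speed of vinyl I/Li exchange at −78 °C), migration of carbon rather than oxygen (secured by the non-migrating pinacolato ligand), and attack of iodine on the boronate rather than on the six neutral trisubstituted alkenes or the arene (secured by the far higher nucleophilicity of the ate complex at −78 °C).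

Step 15
Reactants: 24 1,4-dimethoxy-2-methyl-3-[(2E,6E,10E,14E,18E,22E,27R)-3,7,11,15,19,23,27,31-octamethyldotriaconta-2,6,10,14,18,22,30-heptaen-1-yl]naphthalene
Product: 25 target CNP0319612.1 2-methyl-3-[(2E,6E,10E,14E,18E,22E,27R)-3,7,11,15,19,23,27,31-octamethyldotriaconta-2,6,10,14,18,22,30-heptaen-1-yl]naphthalene-1,4-dione
Conditions: CAN, MeCN/H2O/CH2Cl2, 0 °C
Reagents that add atoms: water, O
Why: Oxidative demethylation of a 2,3-dialkyl-1,4-dimethoxynaphthalene with cerium(IV) (water adds to the arene radical cation and methanol is expelled) is the standard way to unmask menaquinones and should be fast enough to spare the polyprenyl chain.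

**Compound list**

1 | geraniol, (2E)-3,7-dimethylocta-2,6-dien-1-ol | CC(C)=CCC/C(C)=C/CO | starting material
2 | geranyl tert-butyldimethylsilyl ether | CC(C)=CCC/C(C)=C/CO[Si](C)(C)C(C)(C)C | intermediate
3 | (2E,6E)-8-[(tert-butyldimethylsilyl)oxy]-2,6-dimethylocta-2,6-dien-1-ol | OC/C(C)=C/CC/C(C)=C/CO[Si](C)(C)C(C)(C)C | intermediate
4 | {[(2E,6E)-8-bromo-3,7-dimethylocta-2,6-dien-1-yl]oxy}(tert-butyl)dimethylsilane | BrC/C(C)=C/CC/C(C)=C/CO[Si](C)(C)C(C)(C)C | intermediate
5 | (S)-citronellyl bromide, (6S)-8-bromo-2,6-dimethyloct-2-ene | CC(C)=CCC[C@H](C)CCBr | starting material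
6 | (S)-citronellylmagnesium bromide, [(3S)-3,7-dimethyloct-6-en-1-yl]magnesium bromide | CC(C)=CCC[C@H](C)CC[Mg]Br | intermediate (not isolated)
7 | tert-butyldimethyl{[(2E,6E,11R)-3,7,11,15-tetramethylhexadeca-2,6,14-trien-1-yl]oxy}silane | CC(C)=CCC[C@H](C)CCC/C(C)=C/CC/C(C)=C/CO[Si](C)(C)C(C)(C)C | intermediate
8 | (2E,6E,11R)-3,7,11,15-tetramethylhexadeca-2,6,14-trien-1-ol | CC(C)=CCC[C@H](C)CCC/C(C)=C/CC/C(C)=C/CO | intermediate
9 | (2E,6E,11R)-1-bromo-3,7,11,15-tetramethylhexadeca-2,6,14-triene | CC(C)=CCC[C@H](C)CCC/C(C)=C/CC/C(C)=C/CBr | intermediate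
10 | 4,4,5,5-tetramethyl-2-[(3E,7E,12R)-4,8,12,16-tetramethylheptadeca-3,7,15-trien-1-yl]-1,3,2-dioxaborolane | CC(C)=CCC[C@H](C)CCC/C(C)=C/CC/C(C)=C/CCB1OC(C)(C)C(C)(C)O1 | intermediate
11 | 1,4-dimethoxy-2-methylnaphthalene | COc1c(C)cc(OC)c2ccccc12 | starting material
12 | 2-bromo-1,4-dimethoxy-3-methylnaphthalene | COc1c(C)c(Br)c(OC)c2ccccc12 | intermediate
13 | (2E,6E)-farnesyl bromide, (2E,6E)-1-bromo-3,7,11-trimethyldodeca-2,6,10-triene | CC(C)=CCC/C(C)=C/CC/C(C)=C/CBr | starting material
14 | (1,4-dimethoxy-3-methylnaphthalen-2-yl)magnesium bromide | COc1c(C)c([Mg]Br)c(OC)c2ccccc12 | intermediate (not isolated)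
15 | 1,4-dimethoxy-2-methyl-3-[(2E,6E)-3,7,11-trimethyldodeca-2,6,10-trien-1-yl]naphthalene | CC(C)=CCC/C(C)=C/CC/C(C)=C/Cc1c(C)c(OC)c2ccccc2c1OC | intermediate
16 | (2E,6E,10E)-12-(1,4-dimethoxy-3-methylnaphthalen-2-yl)-2,6,10-trimethyldodeca-2,6,10-trien-1-ol | OC/C(C)=C/CC/C(C)=C/CC/C(C)=C/Cc1c(C)c(OC)c2ccccc2c1OC | intermediate
17 | 2-[(2E,6E,10E)-12-bromo-3,7,11-trimethyldodeca-2,6,10-trien-1-yl]-1,4-dimethoxy-3-methylnaphthalene | BrC/C(C)=C/CC/C(C)=C/CC/C(C)=C/Cc1c(C)c(OC)c2ccccc2c1OC | intermediate
18 | N-tert-butyl aldimine of 19 (E at C=N) | CC(C)(C)/N=C/CC/C(C)=C/CC/C(C)=C/CC/C(C)=C/Cc1c(C)c(OC)c2ccccc2c1OC | intermediate (not isolated)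
19 | (4E,8E,12E)-14-(1,4-dimethoxy-3-methylnaphthalen-2-yl)-4,8,12-trimethyltetradeca-4,8,12-trienal | O=CCC/C(C)=C/CC/C(C)=C/CC/C(C)=C/Cc1c(C)c(OC)c2ccccc2c1OC | intermediate
20 | 2-[(2E,6E,10E,14Z)-15-iodo-3,7,11-trimethylhexadeca-2,6,10,14-tetraen-1-yl]-1,4-dimethoxy-3-methylnaphthalene (iodine cis to C13) | C/C(I)=C/CC/C(C)=C/CC/C(C)=C/CC/C(C)=C/Cc1c(C)c(OC)c2ccccc2c1OC | intermediate
21 | C15-lithio analogue of 20 (lithium in place of iodine, cis to C13, geometry retained) | C/C([Li])=C/CC/C(C)=C/CC/C(C)=C/CC/C(C)=C/Cc1c(C)c(OC)c2ccccc2c1OC | intermediate (not isolated)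
22 | lithium boronate complex: pinacolato boron carrying the C21 alkyl group of 10 and the alkenyl group of 21 | [Li+].C/C(=C/CC/C(C)=C/CC/C(C)=C/CC/C(C)=C/Cc1c(C)c(OC)c2ccccc2c1OC)[B-]3(CC/C=C(\C)CC/C=C(\C)CCC[C@@H](C)CCC=C(C)C)OC(C)(C)C(C)(C)O3 | intermediate (not isolated)
23 | β-iodoalkyl pinacol boronic ester: C15′ bears CH3, Bpin and the migrated C16′ chain, C14′ bears iodine, anti addition (one of the two anti adducts drawn; the other is inverted at both C14′ and C15′; both give the same alkene) | CC(C)=CCC[C@H](C)CCC/C(C)=C/CC/C(C)=C/CC[C@](C)(B1OC(C)(C)C(C)(C)O1)[C@H](I)CC/C(C)=C/CC/C(C)=C/CC/C(C)=C/Cc1c(C)c(OC)c2ccccc2c1OC | intermediate (not isolated)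
24 | 1,4-dimethoxy-2-methyl-3-[(2E,6E,10E,14E,18E,22E,27R)-3,7,11,15,19,23,27,31-octamethyldotriaconta-2,6,10,14,18,22,30-heptaen-1-yl]naphthalene | CC(C)=CCC[C@H](C)CCC/C(C)=C/CC/C(C)=C/CC/C(C)=C/CC/C(C)=C/CC/C(C)=C/CC/C(C)=C/Cc1c(C)c(OC)c2ccccc2c1OC | intermediate
25 | CNP0319612.1, 2-methyl-3-[(2E,6E,10E,14E,18E,22E,27R)-3,7,11,15,19,23,27,31-octamethyldotriaconta-2,6,10,14,18,22,30-heptaen-1-yl]naphthalene-1,4-dione | CC(C)=CCC[C@H](C)CCC/C(C)=C/CC/C(C)=C/CC/C(C)=C/CC/C(C)=C/CC/C(C)=C/CC/C(C)=C/CC1=C(C)C(=O)c2ccccc2C1=O | target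

**Step count and risks**

Total step count: 15. Longest linear sequence: 9 steps (steps 1–7, 14, 15); the right-hand branch is 8 steps (steps 8–13, 14, 15).

Steps most likely to fail:

Step 14. The alkenyllithium may be captured incompletely by the boronic ester, iodine may be consumed by the polyene or the arene, or part of the material may follow a syn-elimination path and erode the 14′E geometry. The fallback sets out from 19 and 10 and comes back at 24, using a retentive Pd coupling with the opposite halide geometry. Aldehyde 19 would be homologated with the Ohira–Bestmann reagent (K2CO3, MeOH) to the terminal alkyne 1,4-dimethoxy-2-methyl-3-[(2E,6E,10E)-3,7,11-trimethylpentadeca-2,6,10-trien-14-yn-1-yl]naphthalene F1, and C-methylated (n-BuLi, MeI) to the 2-alkyne F2. Hydrozirconation with a slight excess of Cp2Zr(H)Cl, which places zirconium on the methyl-bearing carbon, and iodination would give the (14E)-15-iodo isomer of 20 F3. Boronate 10 would be converted with KHF2 into the potassium alkyltrifluoroborate F4, and Suzuki–Miyaura coupling of F4 with F3 (PdCl2(dppf), Cs2CO3, THF/H2O, 80 °C) should give 24 with retention.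

Step 10. The allylic oxidation may show poor site selectivity among the three trisubstituted alkenes and the doubly activated ArCH2 position, with over-oxidation to the enal or attack on the electron-rich arene. The fallback sets out from 12 and comes back at 19, bypassing steps 10–12 by terminal alkene cleavage instead of allylic oxidation. The arylmagnesium bromide 14 from 12 would be allylated (CuBr·SMe2) with (2E,6E,10E)-geranylgeranyl bromide F5, made from commercial all-E geranylgeraniol with PBr3, to give the geranylgeranyl arene F6. Terminal-selective bromohydrin formation (NBS, THF/H2O, 0 °C) would give the racemic bromohydrin F7, base closure (K2CO3, MeOH) the terminal epoxide F8, and periodic acid cleavage (H5IO6, THF/Et2O) should give aldehyde 19.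

Step 13. The α-iodo ylide olefination may stall at low conversion and lose Z selectivity, with des-iodo alkene and E-iodide by-products that would carry through as the 14′Z isomer. The fallback sets out from 19 and comes back at 21, inside step 14. Corey–Fuchs dibromo-olefination (CBr4, PPh3, CH2Cl2, 0 °C) would give the 1,1-dibromoalkene F9. Pd-catalysed trans-selective monomethylation (Me2Zn, Pd(DPEphos)Cl2, THF) replaces the bromine trans to the chain and should give the (Z)-2-bromo-2-alkene F10, with bromine cis to C13. Bromine–lithium exchange (t-BuLi, 2 equiv, −78 °C) then gives alkenyllithium 21, which enters the boronate formation of step 14 unchanged.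

**Further compounds**

F1 | step 14 | 1,4-dimethoxy-2-methyl-3-[(2E,6E,10E)-3,7,11-trimethylpentadeca-2,6,10-trien-14-yn-1-yl]naphthalene | C#CCC/C(C)=C/CC/C(C)=C/CC/C(C)=C/Cc1c(C)c(OC)c2ccccc2c1OC
F2 | step 14 | 1,4-dimethoxy-2-methyl-3-[(2E,6E,10E)-3,7,11-trimethylhexadeca-2,6,10-trien-14-yn-1-yl]naphthalene | CC#CCC/C(C)=C/CC/C(C)=C/CC/C(C)=C/Cc1c(C)c(OC)c2ccccc2c1OC
F3 | step 14 | 2-[(2E,6E,10E,14E)-15-iodo-3,7,11-trimethylhexadeca-2,6,10,14-tetraen-1-yl]-1,4-dimethoxy-3-methylnaphthalene (iodine trans to C13) | C/C(I)=C\CC/C(C)=C/CC/C(C)=C/CC/C(C)=C/Cc1c(C)c(OC)c2ccccc2c1OC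
F4 | step 14 | potassium trifluoro[(3E,7E,12R)-4,8,12,16-tetramethylheptadeca-3,7,15-trien-1-yl]borate | [K+].F[B-](F)(F)CC/C=C(\C)CC/C=C(\C)CCC[C@@H](C)CCC=C(C)C
F5 | step 10 | (2E,6E,10E)-geranylgeranyl bromide | CC(C)=CCC/C(C)=C/CC/C(C)=C/CC/C(C)=C/CBr
F6 | step 10 | 1,4-dimethoxy-2-methyl-3-[(2E,6E,10E)-3,7,11,15-tetramethylhexadeca-2,6,10,14-tetraen-1-yl]naphthalene | CC(C)=CCC/C(C)=C/CC/C(C)=C/CC/C(C)=C/Cc1c(C)c(OC)c2ccccc2c1OC
F7 | step 10 | (6E,10E,14E)-3-bromo-16-(1,4-dimethoxy-3-methylnaphthalen-2-yl)-2,6,10,14-tetramethylhexadeca-6,10,14-trien-2-ol (racemic at C3) | CC(C)(O)C(Br)CC/C(C)=C/CC/C(C)=C/CC/C(C)=C/Cc1c(C)c(OC)c2ccccc2c1OC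
F8 | step 10 | terminal 14,15-epoxide of F6 (racemic), 3-[(3E,7E,11E)-13-(1,4-dimethoxy-3-methylnaphthalen-2-yl)-3,7,11-trimethyltrideca-3,7,11-trien-1-yl]-2,2-dimethyloxirane | CC1(C)OC1CC/C(C)=C/CC/C(C)=C/CC/C(C)=C/Cc2c(C)c(OC)c3ccccc3c2OC
F9 | step 13 | 2-[(2E,6E,10E)-15,15-dibromo-3,7,11-trimethylpentadeca-2,6,10,14-tetraen-1-yl]-1,4-dimethoxy-3-methylnaphthalene | BrC(Br)=CCC/C(C)=C/CC/C(C)=C/CC/C(C)=C/Cc1c(C)c(OC)c2ccccc2c1OC
F10 | step 13 | 2-[(2E,6E,10E,14Z)-15-bromo-3,7,11-trimethylhexadeca-2,6,10,14-tetraen-1-yl]-1,4-dimethoxy-3-methylnaphthalene (bromine cis to C13) | C/C(Br)=C/CC/C(C)=C/CC/C(C)=C/CC/C(C)=C/Cc1c(C)c(OC)c2ccccc2c1OC
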